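## Retrosynthetic overview

- Numbering (daucane): ring A is the cyclopentane C1–C5 (C1 the methyl-bearing quaternary fusion carbon, C4 the isopropyl carbinol, C5 the fusion CH); ring B is the cycloheptene C1, C5, C6 (ester carbinol), C7, C8(CH3)=C9, C10.
- The C6–O ester bond is cut first, giving the 4,6-diol and O-silyl p-coumaric acid; the diol comes from the C6 ketone by reduction directed by the C4 hydroxyl, and the ketone from a C5=C6 methyl enol ether.
- The strategy rests on ring B: its oxygen sits on C6 next to fusion carbon C5, and C8(CH3)=C9 lies where the central bond of a 2-methylbutadiene ends up after a (4+3) union. Ring B is therefore isoprene (C7–C10) plus a C6–C5–C1 unit in the form of a chromium methoxy(cyclopentenyl)carbene. Bonds C6–C7 and C1–C10 form by cyclopropanation and divinylcyclopropane Cope rearrangement.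
- Ring A is made first, from (S)-terpinen-4-ol by ozonolysis and aldol ring contraction. Ring B is closed second. C4 is the only stereocentre carried in and relays to C1, then C5, then C6.

Key step: step 7

Assumption: commercial (S)-(+)-terpinen-4-ol is taken as enantiomerically pure. Where an unisolated intermediate forms as a stereoisomer mixture at centres that are destroyed later, one isomer (for the cyclopropane, the productive one) is drawn.

## Route

Step 1
Reactants: 1 (S)-terpinen-4-ol
Product: 2 (S)-tert-butyldimethyl{[4-methyl-1-(propan-2-yl)cyclohex-3-en-1-yl]oxy}silane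
Conditions: TBSOTf, 2,6-lutidine, CH2Cl2, 0 °C → rt
Reagents that add atoms: tert-butyldimethylsilyl triflate, CC(C)(C)[Si](C)(C)OS(=O)(=O)C(F)(F)F
Why: Silyl triflate silylation of a tertiary alcohol with a hindered base is standard, leaves the stereocentre untouched, and masks the hydroxyl that would otherwise allow retro-aldol cleavage or dehydration once the ring is opened.

Step 2
Reactants: 2 (S)-tert-butyldimethyl{[4-methyl-1-(propan-2-yl)cyclohex-3-en-1-yl]oxy}silane
Product: 4 (S)-3-(tert-butyldimethylsilyloxy)-6-oxo-3-(propan-2-yl)heptanal, via secondary ozonide 3 (not isolated)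
Conditions: O3, CH2Cl2, −78 °C; then Me2S, −78 °C → rt
Reagents that add atoms: ozone, [O-][O+]=O
Why: Ozonolysis with reductive work-up (Criegee mechanism) cleaves the only C=C bond to the 1,6-keto aldehyde and cannot affect the quaternary carbinol carbon.

Step 3
Reactants: 4 (S)-3-(tert-butyldimethylsilyloxy)-6-oxo-3-(propan-2-yl)heptanal
Product: 5 (R)-5-(tert-butyldimethylsilyloxy)-2-methyl-5-(propan-2-yl)cyclopent-1-ene-1-carbaldehyde
Conditions: piperidine, AcOH, toluene, 4 Å MS, rt → 60 °C
Reagents that add atoms: none
Why: Amine-mediated intramolecular aldol condensation, in which the piperidine enamine of the aldehyde attacks the methyl ketone to close the five-membered ring and dehydration gives the tetrasubstituted enal; this is the regiochemistry established for 6-oxoheptanals under piperidinium acetate, and the quaternary carbinol centre cannot epimerise.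

Step 4
Reactants: 5 (R)-5-(tert-butyldimethylsilyloxy)-2-methyl-5-(propan-2-yl)cyclopent-1-ene-1-carbaldehyde
Product: 6 (R)-5-(tert-butyldimethylsilyloxy)-2-methyl-5-(propan-2-yl)cyclopent-1-ene-1-carboxylic acid
Conditions: NaClO2, NaH2PO4, 2-methyl-2-butene, t-BuOH/H2O, rt
Reagents that add atoms: sodium chlorite NaClO2, [Na+].[O-]Cl=O
Why: Pinnick oxidation converts hindered α,β-unsaturated aldehydes to the acids without touching the alkene or the silyl ether, the added alkene scavenging hypochlorous acid.

Step 5
Reactants: 6 (R)-5-(tert-butyldimethylsilyloxy)-2-methyl-5-(propan-2-yl)cyclopent-1-ene-1-carboxylic acid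
Product: 7 (R)-5-(tert-butyldimethylsilyloxy)-2-methyl-5-(propan-2-yl)cyclopent-1-ene-1-carbonyl chloride
Conditions: 1-chloro-N,N,2-trimethylprop-1-en-1-amine, CH2Cl2, 0 °C → rt; used crude
Reagents that add atoms: 1-chloro-N,N,2-trimethylprop-1-en-1-amine (Ghosez reagent), CC(C)=C(Cl)N(C)C
Why: The Ghosez α-chloroenamine forms the acid chloride under neutral conditions without free HCl, which protects the tertiary silyl ether.

Step 6
Reactants: 7 (R)-5-(tert-butyldimethylsilyloxy)-2-methyl-5-(propan-2-yl)cyclopent-1-ene-1-carbonyl chloride; 8 hexacarbonylchromium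
Product: 11 pentacarbonyl{methoxy[(R)-5-(tert-butyldimethylsilyloxy)-2-methyl-5-(propan-2-yl)cyclopent-1-en-1-yl]methylidene}chromium, via dipotassium pentacarbonylchromate 9 (not isolated), via potassium acylchromate 10 (not isolated)
Conditions: Cr(CO)6, C8K (2 equiv), THF, −78 → 0 °C; then 7, −78 → 0 °C; then Me3OBF4, CH2Cl2, 0 °C
Reagents that add atoms: trimethyloxonium tetrafluoroborate, C[O+](C)C.F[B-](F)(F)F
Why: Semmelhack–Hegedus carbene synthesis, in which the pentacarbonylchromate dianion displaces chloride from the acid chloride to give the acylchromate and the Meerwein salt alkylates it on oxygen to give the Fischer methoxycarbene; this avoids having to generate a tetrasubstituted cyclopentenyllithium.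

Step 7
Reactants: 11 pentacarbonyl{methoxy[(R)-5-(tert-butyldimethylsilyloxy)-2-methyl-5-(propan-2-yl)cyclopent-1-en-1-yl]methylidene}chromium; 12 isoprene
Product: 14 (1R,4R)-4-(tert-butyldimethylsilyloxy)-6-methoxydauca-5,8-diene, via cis-divinylcyclopropane 13 (not isolated)
Conditions: isoprene (10 equiv), toluene, sealed tube, Ar, dark, 90 °C then 130 °C
Reagents that add atoms: none
Why: On heating, 11 loses CO, the more electron-rich 1,1-disubstituted double bond of isoprene binds, and the electrophilic carbene carbon C6 closes a chromacyclobutane with the CH2 terminus C7; reductive elimination then joins C6 to C8 to give cyclopropane 13 with the cyclopentenyl group on C6 and the vinyl group on C8. The cis isomer of 13 undergoes the divinylcyclopropane Cope rearrangement through the boat transition state (C6–C8 breaks, C1–C10 forms, strain release paying for the quaternary centre), and trans isomers should be returned by reversible opening of the weak, doubly allylic, methoxy-bearing C6–C8 bond at the higher temperature. The closest known reaction type is the tandem cyclopropanation/Cope formal (4+3) cycloaddition of alkenyl Fischer carbene complexes with 1,3-dienes. The three-membered ring closes by carbene transfer to the alkene, and ring B closes by the [3,3] sigmatropic shift, which leaves the enol ether C5=C6 and the alkene C8=C9 in their final places. The only new stereocentre, C1, is controlled by C4: the silyl group, held anti to the geminal isopropyl group, should lie over the upper face of the cyclopentene, so the C8–C9=C10 arm stacks under the ring and C10 bonds to C1 cis to isopropyl. The step needs site selectivity for the methyl-bearing alkene of isoprene (expected from its higher nucleophilicity), suppression of the carbene Diels–Alder pathway (expected from the tetrasubstituted, hindered cyclopentene) and the facial selectivity just described.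

Step 8
Reactants: 14 (1R,4R)-4-(tert-butyldimethylsilyloxy)-6-methoxydauca-5,8-diene
Product: 15 (1R,4R,5R)-4-(tert-butyldimethylsilyloxy)dauc-8-en-6-one
Conditions: 1 M aq. HCl, THF, 0 °C → rt
Reagents that add atoms: water, O
Why: Enol ether hydrolysis starts with protonation at C5, which should occur on the face away from the silyl ether and the angular methyl group and give the trans-fused ketone; this is also expected to be the more stable epimer (C6 anti to isopropyl), so enolisation in the same acid can only reinforce it, and the conditions are kept mild to hold C8=C9 out of conjugation.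

Step 9
Reactants: 15 (1R,4R,5R)-4-(tert-butyldimethylsilyloxy)dauc-8-en-6-one
Product: 16 (1R,4R,5R)-4-hydroxydauc-8-en-6-one
Conditions: HF·pyridine, pyridine, THF, 0 °C → rt
Reagents that add atoms: none
Why: Fluoride cleavage of the tertiary silyl ether under buffered, weakly acidic conditions, chosen because a basic fluoride source could open ring A of the β-hydroxy ketone by retro-aldol reaction.

Step 10
Reactants: 16 (1R,4R,5R)-4-hydroxydauc-8-en-6-one
Product: 17 (1R,4R,5S,6S)-dauc-8-ene-4,6-diol (jaeschkeanadiol)
Conditions: Me4NBH(OAc)3, MeCN/AcOH (1:1), −30 → 0 °C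
Reagents that add atoms: none
Why: Evans–Saksena hydroxyl-directed reduction, in which the C4 hydroxyl exchanges onto boron and delivers hydride intramolecularly to the C6 carbonyl from the face on which C4 sits, giving the anti 1,3-diol with the new hydroxyl on the opposite face.

Step 11
Reactants: 18 (E)-4-hydroxycinnamic acid
Product: 20 (E)-3-[4-(tert-butyldimethylsilyloxy)phenyl]prop-2-enoic acid, via bis-silyl derivative 19 (not isolated)
Conditions: TBSCl (2.5 equiv), imidazole, DMF, rt; then AcOH/THF/H2O, rt
Reagents that add atoms: tert-butyldimethylsilyl chloride, CC(C)(C)[Si](C)(C)Cl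
Why: Exhaustive silylation followed by selective hydrolysis of the labile silyl ester leaves the aryl silyl ether, which prevents self-acylation of the phenol in the coupling; the E alkene is not involved.

Step 12
Reactants: 17 (1R,4R,5S,6S)-dauc-8-ene-4,6-diol; 20 (E)-3-[4-(tert-butyldimethylsilyloxy)phenyl]prop-2-enoic acid
Product: 21 (1R,4R,5S,6S)-4-hydroxydauc-8-en-6-yl (E)-3-[4-(tert-butyldimethylsilyloxy)phenyl]prop-2-enoate
Conditions: EDC·HCl, DMAP, CH2Cl2, rt
Reagents that add atoms: none
Why: Steglich esterification acylates only the secondary C6 hydroxyl because the tertiary C4 hydroxyl is inert to DMAP acyl transfer, and C6 keeps its configuration because its C–O bond is not broken.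

Step 13
Reactants: 21 (1R,4R,5S,6S)-4-hydroxydauc-8-en-6-yl (E)-3-[4-(tert-butyldimethylsilyloxy)phenyl]prop-2-enoate
Product: 22 (1R,4R,5S,6S)-4-hydroxydauc-8-en-6-yl (E)-3-(4-hydroxyphenyl)prop-2-enoate (CNP0265426.1)
Conditions: TBAF, AcOH, THF, 0 °C
Reagents that add atoms: none
Why: Fluoride-induced desilylation of the aryl silyl ether is fast at 0 °C, and acetic acid buffering keeps the phenoxide from attacking the cinnamate ester.

## Compound list

1 | (S)-terpinen-4-ol | CC1=CC[C@](O)(C(C)C)CC1 | starting material
2 | (S)-tert-butyldimethyl{[4-methyl-1-(propan-2-yl)cyclohex-3-en-1-yl]oxy}silane | CC1=CC[C@](O[Si](C)(C)C(C)(C)C)(C(C)C)CC1 | intermediate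
3 | secondary ozonide of 2, a 7,8,9-trioxabicyclo[4.2.1]nonane (one of the two bridge diastereomers drawn) | C[C@@]12CC[C@@](O[Si](C)(C)C(C)(C)C)(C(C)C)C[C@@H](OO1)O2 | intermediate
4 | (S)-3-(tert-butyldimethylsilyloxy)-6-oxo-3-(propan-2-yl)heptanal | CC(=O)CC[C@@](O[Si](C)(C)C(C)(C)C)(C(C)C)CC=O | intermediate
5 | (R)-5-(tert-butyldimethylsilyloxy)-2-methyl-5-(propan-2-yl)cyclopent-1-ene-1-carbaldehyde | O=CC1=C(C)CC[C@@]1(O[Si](C)(C)C(C)(C)C)C(C)C | intermediate
6 | (R)-5-(tert-butyldimethylsilyloxy)-2-methyl-5-(propan-2-yl)cyclopent-1-ene-1-carboxylic acid | OC(=O)C1=C(C)CC[C@@]1(O[Si](C)(C)C(C)(C)C)C(C)C | intermediate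
7 | (R)-5-(tert-butyldimethylsilyloxy)-2-methyl-5-(propan-2-yl)cyclopent-1-ene-1-carbonyl chloride | ClC(=O)C1=C(C)CC[C@@]1(O[Si](C)(C)C(C)(C)C)C(C)C | intermediate
8 | hexacarbonylchromium | O=C=[Cr](=C=O)(=C=O)(=C=O)(=C=O)=C=O | starting material
9 | dipotassium pentacarbonylchromate K2Cr(CO)5 | [K+].[K+].O=C=[Cr-2](=C=O)(=C=O)(=C=O)=C=O | intermediate
10 | potassium pentacarbonyl(acyl)chromate of 7 | [K+].[O-]C(=[Cr](=C=O)(=C=O)(=C=O)(=C=O)=C=O)C1=C(C)CC[C@@]1(O[Si](C)(C)C(C)(C)C)C(C)C | intermediate
11 | pentacarbonyl{methoxy[(R)-5-(tert-butyldimethylsilyloxy)-2-methyl-5-(propan-2-yl)cyclopent-1-en-1-yl]methylidene}chromium | COC(=[Cr](=C=O)(=C=O)(=C=O)(=C=O)=C=O)C1=C(C)CC[C@@]1(O[Si](C)(C)C(C)(C)C)C(C)C | intermediate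
12 | isoprene | C=CC(C)=C | starting material
13 | 1-methoxy-2-methyl-2-vinylcyclopropane bearing the cyclopentenyl group of 11 on C1, cyclopentenyl and vinyl cis (productive diastereomer drawn) | CO[C@]1(C[C@]1(C)C=C)C2=C(C)CC[C@@]2(O[Si](C)(C)C(C)(C)C)C(C)C | intermediate
14 | (1R,4R)-4-(tert-butyldimethylsilyloxy)-6-methoxydauca-5,8-diene | CC1=CC[C@@]2(C)CC[C@@](O[Si](C)(C)C(C)(C)C)(C(C)C)C2=C(OC)C1 | intermediate
15 | (1R,4R,5R)-4-(tert-butyldimethylsilyloxy)dauc-8-en-6-one, trans-fused | CC1=CC[C@@]2(C)CC[C@@](O[Si](C)(C)C(C)(C)C)(C(C)C)[C@@H]2C(=O)C1 | intermediate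
16 | (1R,4R,5R)-4-hydroxydauc-8-en-6-one | CC1=CC[C@@]2(C)CC[C@@](O)(C(C)C)[C@@H]2C(=O)C1 | intermediate
17 | (1R,4R,5S,6S)-dauc-8-ene-4,6-diol (jaeschkeanadiol) | CC1=CC[C@@]2(C)CC[C@@](O)(C(C)C)[C@@H]2[C@@H](O)C1 | intermediate
18 | (E)-4-hydroxycinnamic acid | OC(=O)/C=C/c1ccc(O)cc1 | starting material
19 | tert-butyldimethylsilyl (E)-3-[4-(tert-butyldimethylsilyloxy)phenyl]prop-2-enoate | CC(C)(C)[Si](C)(C)OC(=O)/C=C/c1ccc(O[Si](C)(C)C(C)(C)C)cc1 | intermediate
20 | (E)-3-[4-(tert-butyldimethylsilyloxy)phenyl]prop-2-enoic acid | OC(=O)/C=C/c1ccc(O[Si](C)(C)C(C)(C)C)cc1 | intermediate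
21 | (1R,4R,5S,6S)-4-hydroxydauc-8-en-6-yl (E)-3-[4-(tert-butyldimethylsilyloxy)phenyl]prop-2-enoate | CC1=CC[C@@]2(C)CC[C@@](O)(C(C)C)[C@@H]2[C@@H](OC(=O)/C=C/c2ccc(O[Si](C)(C)C(C)(C)C)cc2)C1 | intermediate
22 | (1R,4R,5S,6S)-4-hydroxydauc-8-en-6-yl (E)-3-(4-hydroxyphenyl)prop-2-enoate | CC1=CC[C@@]2(C)CC[C@@](O)(C(C)C)[C@@H]2[C@@H](OC(=O)/C=C/c2ccc(O)cc2)C1 | target

## Step count and risks

Total: 13 steps. Longest linear sequence: 12 steps (steps 1–10, 12, 13, from (S)-terpinen-4-ol); step 11 is a one-step side branch.

Steps most likely to fail: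

1. Step 7 (key step). What may go wrong: cyclopropanation of the vinyl instead of the isopropenyl double bond of isoprene; a Cope rearrangement that stalls because the C1 methyl group points into the boat transition state; or C1–C10 bond formation on the silyl ether face, since the isopropyl group may shield as strongly as the silyl ether. Fallback (sets out from 5, returns at 15): ring B would be built bond by bond. Asymmetric allylboration of 5 with the enantiomer of Ipc2B(allyl) that gives the (R)-carbinol would give homoallylic alcohol F1. Anionic oxy-Cope rearrangement (KH, 18-crown-6, THF), through the chair in which the carbinol hydrogen points toward C4, should carry the allyl group to the isopropyl face of C1; protonation and DBU equilibration at C5 would give aldehyde F2. Addition of CH2=C(CH3)CH2MgCl would give dienol F3. Ring-closing metathesis with the second-generation Grubbs catalyst (H2IMes)(PCy3)Cl2Ru=CHPh would close ring B at C8=C9 to cycloheptenol F4, and Dess–Martin oxidation would give 15. Here C1 is set by reagent-controlled chirality transfer from C6, and C5 by equilibration of an aldehyde that has no skipped double bond.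

2. Step 8. What may go wrong: the hindered tetrasubstituted enol ether hydrolyses only under acid strong enough to move C8=C9 into conjugation with the new ketone or to eliminate the tertiary silyl ether, or protonation at C5 occurs on the wrong face and cannot be corrected without that migration. Fallback (sets out from 14, returns at 15): oxidative unmasking. NBS, NaHCO3, aqueous THF, −20 °C would convert the enol ether into α-bromo ketone F5. SmI2, THF/MeOH, −78 °C would then reduce the C5–Br bond to the C5=C6 samarium enolate, which is protonated at once at low temperature to give 15 without any equilibrating acid or base.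

3. Step 6. What may go wrong: electron transfer from, or conjugate attack by, the pentacarbonylchromate dianion on the hindered enoyl chloride in place of acyl substitution. Fallback (sets out from 6, returns at 11): the classical organolithium route to the carbene. Curtius degradation of 6 (DPPA, Et3N, toluene, 80 °C; then 1 M HCl, THF) would pass through acyl azide F6 and vinyl isocyanate F7 to cyclopentanone F8. Condensation with 2,4,6-triisopropylbenzenesulfonyl hydrazide would give trisylhydrazone F9. Shapiro reaction (n-BuLi, TMEDA, THF, −78 → 0 °C), which can only deprotonate the methyl-bearing α-carbon, would give cyclopentenyllithium F10. Addition to Cr(CO)6 would give lithium acylchromate F11, and Me3OBF4 would give 11.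

## Further compounds

F1 | step 7 | (R)-1-[(R)-5-(tert-butyldimethylsilyloxy)-2-methyl-5-(propan-2-yl)cyclopent-1-en-1-yl]but-3-en-1-ol | C=CC[C@@H](O)C1=C(C)CC[C@@]1(O[Si](C)(C)C(C)(C)C)C(C)C
F2 | step 7 | 2-allyl-5-(tert-butyldimethylsilyloxy)-2-methyl-5-(propan-2-yl)cyclopentane-1-carbaldehyde, configured at C1, C4 and C5 as in 15 | C=CC[C@@]1(C)CC[C@@](O[Si](C)(C)C(C)(C)C)(C(C)C)[C@@H]1C=O
F3 | step 7 | 1-[2-allyl-5-(tert-butyldimethylsilyloxy)-2-methyl-5-(propan-2-yl)cyclopentyl]-3-methylbut-3-en-1-ol (both carbinol epimers) | C=CC[C@@]1(C)CC[C@@](O[Si](C)(C)C(C)(C)C)(C(C)C)[C@@H]1C(O)CC(C)=C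
F4 | step 7 | (1R,4R,5S)-4-(tert-butyldimethylsilyloxy)dauc-8-en-6-ol (both C6 epimers) | CC1=CC[C@@]2(C)CC[C@@](O[Si](C)(C)C(C)(C)C)(C(C)C)[C@@H]2C(O)C1
F5 | step 8 | 5-bromo-4-(tert-butyldimethylsilyloxy)dauc-8-en-6-one (C5 epimers) | CC1=CC[C@@]2(C)CC[C@@](O[Si](C)(C)C(C)(C)C)(C(C)C)C2(Br)C(=O)C1
F6 | step 6 | (R)-5-(tert-butyldimethylsilyloxy)-2-methyl-5-(propan-2-yl)cyclopent-1-ene-1-carbonyl azide | [N-]=[N+]=NC(=O)C1=C(C)CC[C@@]1(O[Si](C)(C)C(C)(C)C)C(C)C
F7 | step 6 | (R)-tert-butyl{[2-isocyanato-3-methyl-1-(propan-2-yl)cyclopent-2-en-1-yl]oxy}dimethylsilane | O=C=NC1=C(C)CC[C@@]1(O[Si](C)(C)C(C)(C)C)C(C)C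
F8 | step 6 | (5R)-5-(tert-butyldimethylsilyloxy)-2-methyl-5-(propan-2-yl)cyclopentan-1-one (both C2 epimers) | O=C1C(C)CC[C@@]1(O[Si](C)(C)C(C)(C)C)C(C)C
F9 | step 6 | 2,4,6-triisopropylbenzenesulfonyl hydrazone of F8 | CC(C)c1cc(C(C)C)c(S(=O)(=O)NN=C2C(C)CC[C@@]2(O[Si](C)(C)C(C)(C)C)C(C)C)c(C(C)C)c1
F10 | step 6 | [5-(tert-butyldimethylsilyloxy)-2-methyl-5-(propan-2-yl)cyclopent-1-en-1-yl]lithium, configured as in 11 | [Li]C1=C(C)CC[C@@]1(O[Si](C)(C)C(C)(C)C)C(C)C
F11 | step 6 | lithium pentacarbonyl(acyl)chromate, lithium analogue of 10 | [Li+].[O-]C(=[Cr](=C=O)(=C=O)(=C=O)(=C=O)=C=O)C1=C(C)CC[C@@]1(O[Si](C)(C)C(C)(C)C)C(C)C
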